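**Plan**
1. Retrosynthetic cuts: the four C–O bonds of the two oxiranes (C1–O–C10, C4–O–C5); the C8–O ester bond; the butenolide taken back to a furan fused at C6–C7; the furan bonds C7–C11 and O–C12; the ring bond C6–C7; last, S–C7 and C8–C9 of an open geranic acid chain.
2. Enabling feature: in the ten-membered carbocycle C1–C10, the oxygenated carbons C6 and C8 flank C7, which is a masked cyclic 1,3-diketone. The C6–C7 bond of such a diketone can be made by extruding sulfur from its S-bridged isomer C6(=O)–S–C7. The strained E,E-cyclodecadiene therefore comes from contraction of an easily closed eleven-membered thialactone.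
3. Forward order: chain (C6–C5=C4…C1=C10–C9 from geranic acid, C8/C7 from an ethoxyvinyl unit) → 11-membered thialactone → 10-membered diketone → furan (adds C11–C13) → butenolide by furan dearomatisation → two oxiranes.
4. Helpers removed on the way: the 2-silylethyl thioester (masked thiocarboxylate), the sulfur atom (temporary ring member) and the furan (masked butenolide).
5. Stereochemistry: both E alkenes come from geranic acid and the E-selective SeO2 oxidation. C8 comes from a CBS reduction, and C6 from peripheral hydride addition relayed from C8. C1, C10, C4 and C5 come from peripheral peracid attack on the crown conformer. C2' comes from (R)-3-bromo-2-hydroxy-2-methylpropanoic acid.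

Key step: step 7

Remark: germacrane numbering is used (ring C1–C10; C6 lactone carbinol carbon; C8 ester carbinol carbon; C7=C11 butenolide alkene; C12 lactone C=O; C13 CH2OAc; C14/C15 methyls on C10/C4), and geranic acid is taken as the pure 2E isomer.

Step 1
Reactants: 1 (2E)-geranic acid; 2 2-(trimethylsilyl)ethanethiol
Product: 3 S-[2-(trimethylsilyl)ethyl] (2E)-3,7-dimethylocta-2,6-dienethioate
Conditions: DCC, DMAP (cat.), CH2Cl2, 0 °C → rt
Reagents that add atoms: 2-(trimethylsilyl)ethanethiol (2), C[Si](C)(C)CCS
Why: Steglich-type carbodiimide thioesterification should give the thioester without touching the alkenes (the β,β-disubstituted enoyl unit resists thiol conjugate addition), and the 2-silylethyl group keeps the later thiocarboxylate masked until fluoride is added; no stereocentre is formed.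

Step 2
Reactants: 3 S-[2-(trimethylsilyl)ethyl] (2E)-3,7-dimethylocta-2,6-dienethioate
Product: 4 S-[2-(trimethylsilyl)ethyl] (2E,6E)-8-hydroxy-3,7-dimethylocta-2,6-dienethioate
Conditions: SeO2 (cat.), t-BuOOH, salicylic acid (cat.), CH2Cl2, 0 °C → rt
Reagents that add atoms: selenium dioxide (oxygen carrier), O=[Se]=O; tert-butyl hydroperoxide (terminal oxygen source), CC(C)(C)OO
Why: Riley allylic oxidation (ene reaction, then [2,3]-sigmatropic shift) should attack the electron-rich terminal alkene rather than the thioester-conjugated one and oxidise only the methyl group trans to the chain, which fixes the E geometry of the future C1=C10 alkene and turns C9 into a handle.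

Step 3
Reactants: 4 S-[2-(trimethylsilyl)ethyl] (2E,6E)-8-hydroxy-3,7-dimethylocta-2,6-dienethioate
Product: 5 S-[2-(trimethylsilyl)ethyl] (2E,6E)-8-bromo-3,7-dimethylocta-2,6-dienethioate
Conditions: CBr4, PPh3, CH2Cl2, −20 °C
Reagents that add atoms: tetrabromomethane, BrC(Br)(Br)Br
Why: The Appel reaction should replace the primary allylic hydroxyl by bromide in an SN2 step under neutral conditions, without allylic transposition or loss of alkene geometry.

Step 4
Reactants: 5 S-[2-(trimethylsilyl)ethyl] (2E,6E)-8-bromo-3,7-dimethylocta-2,6-dienethioate; 6 tributyl(1-ethoxyvinyl)stannane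
Product: 7 S-[2-(trimethylsilyl)ethyl] (2E,6E)-9-ethoxy-3,7-dimethyldeca-2,6,9-trienethioate
Conditions: Pd2(dba)3 (cat.), P(2-furyl)3 (cat.), THF, 50 °C
Reagents that add atoms: tributyl(1-ethoxyvinyl)stannane (6), CCCC[Sn](CCCC)(CCCC)C(=C)OCC
Why: Stille coupling of an allylic bromide with an α-alkoxyvinylstannane should form the C8–C9 bond at the unsubstituted allyl terminus with the E alkene retained, and the thioester stays inert because no copper(I) or zinc cofactor is present.

Step 5
Reactants: 7 S-[2-(trimethylsilyl)ethyl] (2E,6E)-9-ethoxy-3,7-dimethyldeca-2,6,9-trienethioate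
Product: 8 S-[2-(trimethylsilyl)ethyl] (2E,6E)-10-bromo-3,7-dimethyl-9-oxodeca-2,6-dienethioate
Conditions: NBS (1 equiv), aq. THF, −20 °C
Reagents that add atoms: N-bromosuccinimide, O=C1CCC(=O)N1Br; water, O
Why: Electrophilic bromination of the enol ether and hydrolysis of the resulting bromo-oxocarbenium ion should give the bromomethyl ketone regiospecifically at C7, because the enol ether is far more nucleophilic than either trisubstituted alkene.

Step 6
Reactants: 8 S-[2-(trimethylsilyl)ethyl] (2E,6E)-10-bromo-3,7-dimethyl-9-oxodeca-2,6-dienethioate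
Product: 10 (3E,7E)-4,8-dimethyl-1-thiacycloundeca-3,7-diene-2,10-dione, via caesium thiocarboxylate 9 (not isolated)
Conditions: CsF, MeCN/DMF, slow syringe-pump addition (high dilution), rt
Reagents that add atoms: none
Why: Fluoride-induced fragmentation of the 2-silylethyl group (as for 2-silylethyl esters and sulfides) should free the soft thiocarboxylate, whose very fast SN2 S-alkylation by the α-bromoketone closes the eleven-membered ring under high dilution without disturbing either alkene.

Step 7
Reactants: 10 (3E,7E)-4,8-dimethyl-1-thiacycloundeca-3,7-diene-2,10-dione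
Product: 12 (4E,8E)-5,9-dimethylcyclodeca-4,8-diene-1,3-dione, via hydroxythiirane 11 (not isolated)
Conditions: PPh3, LiBr, i-Pr2NEt, MeCN, 60 °C; dilute citric acid work-up
Reagents that add atoms: none
Why: Soft enolisation of the C8 ketone toward C7, the only carbon flanked by both sulfur and a carbonyl, lets C7 add across the sulfur atom to the neighbouring C6 thioester carbonyl to give hydroxythiirane 11, and triphenylphosphine then removes sulfur irreversibly so that the C6–C7 bond stays and the ring shrinks from eleven to ten atoms. The closest known reaction type is the Eschenmoser sulfide contraction of S-(2-oxoalkyl) thiocarboxylates to 1,3-diketones, which is also known in ring-contracting form for medium rings. The thiirane closes in the 3-exo-trig mode and the same C6–C7 bond closes the ten-membered carbocycle, so no end-to-end medium-ring cyclisation is needed because sulfur already holds the two reacting carbons 1,3 to each other. No lasting stereocentre is formed (C6 and C7 of 11 return to C=O and CH2) and neither alkene takes part, so both E geometries should carry over. The step needs C7 rather than C9 enolate chemistry and carbonyl rather than conjugate attack: a C9 enolate has no electrophile within reach and simply reprotonates, and Michael addition of C7 to C4 would be a 5-endo-trig closure onto a fully substituted carbon. The P=S bond and the stabilised diketone enolate should pay for the strain of the E,E-cyclodecadiene.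

Step 8
Reactants: 12 (4E,8E)-5,9-dimethylcyclodeca-4,8-diene-1,3-dione; 13 3-chloro-2-oxopropyl acetate
Product: 15 13-acetoxy-6,12-epoxygermacra-1(10)E,4E,6,11-tetraen-8-one (furan ketone), via hydroxydihydrofuran 14 (not isolated)
Conditions: Et3N, MeCN, 0 °C → rt; then PPTS (cat.), 4 Å MS, 40 °C
Reagents that add atoms: 3-chloro-2-oxopropyl acetate (13), CC(=O)OCC(=O)CCl
Why: Feist–Benary furan synthesis: the enolate carbon C7 should add to the doubly activated ketone carbonyl of 13 (future C11), the enolate oxygen then displaces chloride (5-exo-tet, O–C12 bond) and loss of water aromatises, with closure expected through O6 rather than O8 because O6 is the more electron-rich, vinylogously fed oxygen and this mode keeps the linear conjugation C4=C5–C6=C7–C8=O.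

Step 9
Reactants: 15 13-acetoxy-6,12-epoxygermacra-1(10)E,4E,6,11-tetraen-8-one
Product: 16 (8S)-13-acetoxy-6,12-epoxygermacra-1(10)E,4E,6,11-tetraen-8-ol
Conditions: (R)-Me-CBS (cat.), catecholborane, toluene, −78 °C
Reagents that add atoms: none
Why: Corey–Bakshi–Shibata reduction: the ketone should bind to the oxazaborolidine with the flat furyl flank as the large group and the C9 methylene as the small one, so that the (R)-catalyst delivers hydride to give the 8S carbinol (first stereocentre of the route), while catecholborane at −78 °C leaves the trisubstituted alkenes, the furan and the acetate alone.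

Step 10
Reactants: 17 (2R)-3-bromo-2-hydroxy-2-methylpropanoic acid
Product: 19 (2R)-3-chloro-2-hydroxy-2-methylpropanoic acid, via sodium glycidate 18 (not isolated)
Conditions: NaOH (2 equiv), H2O, 0 °C; then conc. HCl, 0 °C → rt
Reagents that add atoms: hydrogen chloride, Cl
Why: Base-induced halohydrin closure to the 2-methylglycidate and acid-mediated SN2 opening by chloride at the unhindered CH2 carbon should exchange bromine for chlorine without touching the quaternary stereocentre, so its configuration is carried over from the chiral pool.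

Step 11
Reactants: 16 (8S)-13-acetoxy-6,12-epoxygermacra-1(10)E,4E,6,11-tetraen-8-ol; 19 (2R)-3-chloro-2-hydroxy-2-methylpropanoic acid
Product: 20 (8S)-13-acetoxy-6,12-epoxygermacra-1(10)E,4E,6,11-tetraen-8-yl (2R)-3-chloro-2-hydroxy-2-methylpropanoate
Conditions: DCC, DMAP, CH2Cl2, 0 °C
Reagents that add atoms: (2R)-3-chloro-2-hydroxy-2-methylpropanoic acid (19), OC(=O)[C@@](C)(O)CCl
Why: Steglich esterification should acylate the secondary C8 hydroxyl with retention at both stereocentres, the tertiary hydroxyl of 19 being too hindered to compete as a nucleophile.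

Step 12
Reactants: 20 (8S)-13-acetoxy-6,12-epoxygermacra-1(10)E,4E,6,11-tetraen-8-yl (2R)-3-chloro-2-hydroxy-2-methylpropanoate
Product: 22 (8S)-13-acetoxy-8-[(2R)-3-chloro-2-hydroxy-2-methylpropanoyloxy]-6-hydroxygermacra-1(10)E,4E,7(11)-trien-12,6-olide (C6 hemiketal), via furan endoperoxide 21 (not isolated)
Conditions: O2, hν (visible), rose bengal (cat.), i-Pr2NEt, CH2Cl2, −78 °C
Reagents that add atoms: dioxygen, O=O
Why: Furan dearomatisation by [4+2] cycloaddition of singlet oxygen and base-induced Kornblum–DeLaMare fragmentation: C12 carries the only bridgehead hydrogen of the endoperoxide and so must become the lactone carbonyl, C6 becomes a hemiketal and the C7=C11 alkene appears in place, the furan reacting much faster than the trisubstituted alkenes and the C6 configuration being erased again in step 13.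

Step 13
Reactants: 22 (8S)-13-acetoxy-8-[(2R)-3-chloro-2-hydroxy-2-methylpropanoyloxy]-6-hydroxygermacra-1(10)E,4E,7(11)-trien-12,6-olide
Product: 24 (6R,8S)-13-acetoxy-8-[(2R)-3-chloro-2-hydroxy-2-methylpropanoyloxy]germacra-1(10)E,4E,7(11)-trien-12,6-olide (O-6 and O-8 both α), via hydroxy acid 23 (not isolated)
Conditions: NaBH4, CeCl3·7H2O, MeOH/THF, −40 °C; then pH 5 phosphate buffer, rt
Reagents that add atoms: none
Why: Luche 1,2-reduction of the ring-opened γ-keto acid tautomer followed by lactonisation: in the crown conformer that puts the C8 ester outside the ring (H-8 eclipsing C13 to relieve A1,3 strain across C7=C11) only the outer face of the C6 carbonyl is open, so hydride should enter there and give the 6α-oxygen cis to O-8, while CeCl3 suppresses conjugate reduction and the esters survive at low temperature.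

Step 14
Reactants: 24 (6R,8S)-13-acetoxy-8-[(2R)-3-chloro-2-hydroxy-2-methylpropanoyloxy]germacra-1(10)E,4E,7(11)-trien-12,6-olide
Product: 26 CNP0255009.1, via 1(10)-monoepoxide 25 (not isolated)
Conditions: mCPBA (2.5 equiv), CH2Cl2 / pH 8 phosphate buffer, 0 °C
Reagents that add atoms: 3-chloroperoxybenzoic acid, OOC(=O)c1cccc(Cl)c1
Why: Prilezhaev epoxidation is stereospecific (E alkene to trans oxirane), and in the crown conformer fixed by C6 and C8 both ring alkenes stand perpendicular to the mean ring plane with their methyl groups on the β face, so peracid should reach only the outer faces and give the 1β,10α (1R,10R) and 4α,5β (4R,5R) oxiranes, the electron-poor tetrasubstituted butenolide alkene staying untouched and the buffer preventing transannular opening.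

**Compound list**
1 | (2E)-geranic acid, (2E)-3,7-dimethylocta-2,6-dienoic acid | CC(C)=CCC/C(C)=C/C(=O)O | starting material
2 | 2-(trimethylsilyl)ethanethiol | C[Si](C)(C)CCS | starting material
3 | S-[2-(trimethylsilyl)ethyl] (2E)-3,7-dimethylocta-2,6-dienethioate | CC(C)=CCC/C(C)=C/C(=O)SCC[Si](C)(C)C | intermediate
4 | S-[2-(trimethylsilyl)ethyl] (2E,6E)-8-hydroxy-3,7-dimethylocta-2,6-dienethioate | OC/C(C)=C/CC/C(C)=C/C(=O)SCC[Si](C)(C)C | intermediate
5 | S-[2-(trimethylsilyl)ethyl] (2E,6E)-8-bromo-3,7-dimethylocta-2,6-dienethioate | BrC/C(C)=C/CC/C(C)=C/C(=O)SCC[Si](C)(C)C | intermediate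
6 | tributyl(1-ethoxyvinyl)stannane | CCCC[Sn](CCCC)(CCCC)C(=C)OCC | starting material
7 | S-[2-(trimethylsilyl)ethyl] (2E,6E)-9-ethoxy-3,7-dimethyldeca-2,6,9-trienethioate | C=C(OCC)C/C(C)=C/CC/C(C)=C/C(=O)SCC[Si](C)(C)C | intermediate
8 | S-[2-(trimethylsilyl)ethyl] (2E,6E)-10-bromo-3,7-dimethyl-9-oxodeca-2,6-dienethioate | BrCC(=O)C/C(C)=C/CC/C(C)=C/C(=O)SCC[Si](C)(C)C | intermediate
9 | caesium (2E,6E)-10-bromo-3,7-dimethyl-9-oxodeca-2,6-dienethioate (free thiocarboxylate) | BrCC(=O)C/C(C)=C/CC/C(C)=C/C(=O)[S-].[Cs+] | intermediate
10 | (3E,7E)-4,8-dimethyl-1-thiacycloundeca-3,7-diene-2,10-dione (11-membered thialactone, C6(=O)–S–C7H2–C8(=O)) | O=C1CSC(=O)/C=C(\C)CC/C=C(\C)C1 | intermediate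
11 | (2E,6E)-1-hydroxy-3,7-dimethyl-11-thiabicyclo[8.1.0]undeca-2,6-dien-9-one (thiirane across C6–C7, transient, configuration at C6/C7 not defined) | O=C1C/C(C)=C/CC/C(C)=C/C2(O)SC12 | intermediate
12 | (4E,8E)-5,9-dimethylcyclodeca-4,8-diene-1,3-dione (C6 and C8 ketones, C7H2 between them) | O=C1CC(=O)/C=C(\C)CC/C=C(\C)C1 | intermediate
13 | 3-chloro-2-oxopropyl acetate (1-acetoxy-3-chloroacetone) | CC(=O)OCC(=O)CCl | starting material
14 | 11-hydroxy-11,12-dihydrofuran precursor of 15 (C11 carbinol, racemic) | C1C/C=C(\C)CC(=O)C2=C(OCC2(O)COC(C)=O)/C=C1\C | intermediate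
15 | 13-acetoxy-6,12-epoxygermacra-1(10)E,4E,6,11-tetraen-8-one (furan fused at C6–C7, C8 ketone) | C1C/C=C(\C)CC(=O)c2c(COC(C)=O)coc2/C=C1\C | intermediate
16 | (8S)-13-acetoxy-6,12-epoxygermacra-1(10)E,4E,6,11-tetraen-8-ol | C1C/C=C(\C)C[C@H](O)c2c(COC(C)=O)coc2/C=C1\C | intermediate
17 | (2R)-3-bromo-2-hydroxy-2-methylpropanoic acid | OC(=O)[C@@](C)(O)CBr | starting material
18 | sodium (2S)-2-methyloxirane-2-carboxylate | [Na+].[O-]C(=O)[C@]1(C)CO1 | intermediate
19 | (2R)-3-chloro-2-hydroxy-2-methylpropanoic acid | OC(=O)[C@@](C)(O)CCl | intermediate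
20 | (8S)-13-acetoxy-6,12-epoxygermacra-1(10)E,4E,6,11-tetraen-8-yl (2R)-3-chloro-2-hydroxy-2-methylpropanoate | C1C/C=C(\C)C[C@H](OC(=O)[C@@](C)(O)CCl)c2c(COC(C)=O)coc2/C=C1\C | intermediate
21 | 6,12-endoperoxide of furan 20 (O–O and O bridges between C6 and C12, C7=C11 alkene) | CC(=O)OCC1=C2[C@@H](OC(=O)[C@@](C)(O)CCl)C/C(C)=C/CC/C(C)=C/C23OOC1O3 | intermediate
22 | (8S)-13-acetoxy-8-[(2R)-3-chloro-2-hydroxy-2-methylpropanoyloxy]-6-hydroxygermacra-1(10)E,4E,7(11)-trien-12,6-olide (equilibrating C6 hemiketal) | CC(=O)OCC1=C2[C@@H](OC(=O)[C@@](C)(O)CCl)C/C(C)=C/CC/C(C)=C/C2(O)OC1=O | intermediate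
23 | (6R,8S)-6-hydroxy seco acid of 24 (C12 acid cis to C6 across C7=C11) | OC(=O)/C(COC(C)=O)=C1/[C@@H](OC(=O)[C@@](C)(O)CCl)C/C(C)=C/CC/C(C)=C/[C@H]1O | intermediate
24 | (6R,8S)-13-acetoxy-8-[(2R)-3-chloro-2-hydroxy-2-methylpropanoyloxy]germacra-1(10)E,4E,7(11)-trien-12,6-olide | CC(=O)OCC1=C2[C@@H](OC(=O)[C@@](C)(O)CCl)C/C(C)=C/CC/C(C)=C/[C@H]2OC1=O | intermediate
25 | (1R,10R)-1,10-epoxide of 24 | CC(=O)OCC1=C2[C@@H](OC(=O)[C@@](C)(O)CCl)C[C@@]3(C)O[C@@H]3CC/C(C)=C/[C@H]2OC1=O | intermediate
26 | CNP0255009.1, (1R,4R,5R,6S,8S,10R)-13-acetoxy-8-[(2R)-3-chloro-2-hydroxy-2-methylpropanoyloxy]-1,10:4,5-diepoxygermacr-7(11)-en-12,6-olide | CC(=O)OCC1=C2[C@@H](OC(=O)[C@@](C)(O)CCl)C[C@@]3(C)O[C@@H]3CC[C@@]3(C)O[C@@H]3[C@H]2OC1=O | target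

Total step count: 14. Longest linear sequence: 13 (steps 1–9 and 11–14).

**Steps most likely to fail**

Step 8. The furan may close through the wrong diketone oxygen, or the chloromethyl carbon may be C-alkylated before the aldol addition takes place.
- The fallback sets out from 12.
- Condensation with pyrrolidine (toluene, 4 Å MS) should occur at the non-conjugated, more electrophilic C8 carbonyl. It should give the vinylogous amide (2E,5E,9E)-5,9-dimethyl-3-(pyrrolidin-1-yl)cyclodeca-2,5,9-trien-1-one F2, in which O6 is the only nucleophilic oxygen.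
- Reaction of this enaminone with 13 and Et3N gives aldol addition at C7 and then O6-alkylation.
- Hydrolysis of the C8 iminium ion with aqueous NaOAc/AcOH and loss of water comes back to the route at 15.

Step 7. Sulfur abstraction from the reversibly formed thiirane may be too slow. Repeated enolisation toward C9 would then let the C1(10) alkene drift into conjugation.
- The fallback sets out from 10 and separates the two events.
- Irreversible deprotonation with LiHMDS (THF, −78 → 0 °C, no thiophile) should drive the S→C acyl shift. This is still an 11 → 10 contraction and should give 2-sulfanyl-(4E,8E)-5,9-dimethylcyclodeca-4,8-diene-1,3-dione F1.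
- Reductive cleavage of the activated C–S bond with zinc in AcOH/THF comes back to the route at 12.

Step 13. Hydride delivery to the C6 carbonyl of the ring-opened keto acid may show poor facial selectivity. The fallback changes the control element from ring conformation to chelation and swaps the order of events.
- It sets out from 16. Photooxygenation of the free alcohol under the conditions of step 12 should give (8S)-13-acetoxy-6,8-dihydroxygermacra-1(10)E,4E,7(11)-trien-12,6-olide F3.
- Narasaka–Prasad reduction (Et2BOMe, NaBH4, THF/MeOH, −78 °C) of its boron chelate between O8 and O6 should give the syn 1,3-dioxygenated (6R,8S)-13-acetoxy-8-hydroxygermacra-1(10)E,4E,7(11)-trien-12,6-olide F4.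
- Steglich esterification of F4 with 19 comes back to the route at 24.

**Further compounds**
F1 | step 7 | 2-sulfanyl-(4E,8E)-5,9-dimethylcyclodeca-4,8-diene-1,3-dione | O=C1C(S)C(=O)/C=C(\C)CC/C=C(\C)C1
F2 | step 8 | (2E,5E,9E)-5,9-dimethyl-3-(pyrrolidin-1-yl)cyclodeca-2,5,9-trien-1-one | C1C/C=C(\C)C/C(N2CCCC2)=C\C(=O)/C=C1\C
F3 | step 13 | (8S)-13-acetoxy-6,8-dihydroxygermacra-1(10)E,4E,7(11)-trien-12,6-olide | CC(=O)OCC1=C2[C@@H](O)C/C(C)=C/CC/C(C)=C/C2(O)OC1=O
F4 | step 13 | (6R,8S)-13-acetoxy-8-hydroxygermacra-1(10)E,4E,7(11)-trien-12,6-olide | CC(=O)OCC1=C2[C@@H](O)C/C(C)=C/CC/C(C)=C/[C@H]2OC1=O
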